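The route rests on closing ring B (C1–C9–C5–C6–C7–C8) last, by joining C1, the enol carbon flanked by the C2 and C9 carbonyls, to C8, the gem-dimethyl carbon, in a biomimetic cationic cyclization. The precursor is a dearomatized acylphloroglucinol: quaternary C5 carries geranyl and an (R)-lavandulol-derived chain ending in a tertiary carbinol at C8, and C1 is the β-carbon of a methyl enol ether. Acid ionizes the carbinol; C1 traps the cation in a chair with C7-prenyl equatorial, and the methyl ether leaves as methanol. One operation thus forges the quaternary–quaternary bond, the bicyclo[3.3.1]nonane core and the C1 stereocenter.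

Key step: step 8

Remark: locants C1–C9 are those of the bicyclo[3.3.1]nonane core of the target (C1 prenyl bridgehead, C3 aroyl carbon, C5 geranyl bridgehead, C7 prenyl-bearing CH, C8 CMe2, C9 bridging ketone) and are kept for the monocyclic precursors; (R)-lavandulol is assumed to be purchasable in enantiopure form.

Step 1
Reactants: 1 3,4-dihydroxybenzonitrile; 2 allyl bromide
Product: 3 3,4-bis(prop-2-en-1-yloxy)benzonitrile
Conditions: allyl bromide (2.2 equiv in all), K2CO3, DMF, 60 °C
Reagents that add atoms: allyl bromide C=CCBr (the second equivalent of 2, which supplies the second allyl group)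
Why: Twofold Williamson ether synthesis, one equivalent of allyl bromide per phenol; allyl is chosen because it should survive the HCl, base and acid steps and is removed at the end without acid or hydrogen.

Step 2
Reactants: 3 3,4-bis(prop-2-en-1-yloxy)benzonitrile; 4 5-methoxyresorcinol
Product: 6 [3,4-bis(prop-2-en-1-yloxy)phenyl](2,4-dihydroxy-6-methoxyphenyl)methanone, via ketiminium chloride 5 (not isolated)
Conditions: ZnCl2, HCl (g), Et2O, 0 °C → rt; then H2O, 100 °C
Reagents that add atoms: water O
Why: Houben–Hoesch acylation, in which the activated nitrile should attack the ring mainly para to one hydroxyl and ortho to the other (less hindered than the carbon between the two hydroxyls, as in related acylations of 5-substituted resorcinols), so that after hydrolysis of 5 the methoxy group sits ortho to the ketone, where it later marks C2.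

Step 3
Reactants: 6 [3,4-bis(prop-2-en-1-yloxy)phenyl](2,4-dihydroxy-6-methoxyphenyl)methanone; 7 geranyl bromide
Product: 8 [3,4-bis(prop-2-en-1-yloxy)phenyl]{3-[(2E)-3,7-dimethylocta-2,6-dien-1-yl]-2,4-dihydroxy-6-methoxyphenyl}methanone
Conditions: KOH, H2O/MeOH, 0 °C → rt
Reagents that add atoms: none
Why: C-allylation of a polyphenolate in protic base (the reaction used for C-prenylation of acylphloroglucinols) should take place at the ring carbon between the two phenoxide oxygens (future C5), the most nucleophilic carbon of a 2,4-dihydroxy-6-methoxyaryl ketone, with the E-alkene untouched by the SN2 displacement.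

Step 4
Reactants: 8 the C-geranyl ketone; 9 prenyl bromide
Product: 10 [3,4-bis(prop-2-en-1-yloxy)phenyl]{3-[(2E)-3,7-dimethylocta-2,6-dien-1-yl]-2,4-dihydroxy-6-methoxy-5-(3-methylbut-2-en-1-yl)phenyl}methanone
Conditions: KOH, H2O/MeOH, 0 °C → rt
Reagents that add atoms: none
Why: A second C-allylation of the same type at the only ring C–H left (future C1, between the para hydroxyl and the methoxy group), where rearomatization should make it faster than dearomatizing attack at the already substituted C5.

Step 5
Reactants: 11 (R)-lavandulol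
Product: 12 (2S)-3-methyl-2-(3-methylbut-2-en-1-yl)butane-1,3-diol
Conditions: Co(acac)2 (20 mol %), PhSiH3, O2 (1 atm), THF, rt
Reagents that add atoms: dioxygen O=O
Why: Mukaiyama hydration (cobalt hydride hydrogen-atom transfer, then O2 capture) is Markovnikov and strongly favours the 1,1-disubstituted alkene over the trisubstituted prenyl alkene, and fast O2 capture leaves the neighbouring stereocenter untouched (its descriptor changes from R to S only because the CIP priorities change).

Step 6
Reactants: 12 (2S)-3-methyl-2-(3-methylbut-2-en-1-yl)butane-1,3-diol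
Product: 13 (2S)-3-hydroxy-3-methyl-2-(3-methylbut-2-en-1-yl)butyl trifluoromethanesulfonate
Conditions: Tf2O, 2,6-lutidine, CH2Cl2, −78 °C
Reagents that add atoms: triflic anhydride O=S(=O)(OS(=O)(=O)C(F)(F)F)C(F)(F)F
Why: Chemoselective O-sulfonylation, in which the primary hydroxyl reacts at −78 °C while the hindered tertiary one does not; the crude triflate is used cold at once to forestall oxetane formation.

Step 7
Reactants: 10 the geranyl/prenyl ketone; 13 the hydroxy triflate
Product: 15 (6R)-4-[3,4-bis(prop-2-en-1-yloxy)benzoyl]-6-[(2E)-3,7-dimethylocta-2,6-dien-1-yl]-5-hydroxy-6-[(2S)-3-hydroxy-3-methyl-2-(3-methylbut-2-en-1-yl)butyl]-3-methoxy-2-(3-methylbut-2-en-1-yl)cyclohexa-2,4-dien-1-one, via dilithium bis-phenoxide 14 (not isolated)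
Conditions: LiN(SiMe3)2 (2.0 equiv), THF, 0 °C; then 13, −40 → 0 °C; cold 0.5 M HCl work-up; chromatography
Reagents that add atoms: none
Why: Alkylative dearomatization, in which the lithium-chelated dianion should be C-alkylated by the primary triflate at C5, the carbon flanked by both O–Li groups (the site where exhaustive alkylation of 2,4-dihydroxy-6-methoxyaryl ketones builds the quaternary carbon), while the side-chain stereocenter lies β to the reacting carbon and is untouched; the chiral triflate is not expected to differentiate the two faces of C5 strongly, so the new quaternary stereocenter is secured by chromatographic isolation of the (6R) diastereomer 15 from its C5 epimer.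

Step 8
Reactants: 15 the (6R) dienone
Product: 17 (1R,5R,7S)-3-[3,4-bis(prop-2-en-1-yloxy)benzoyl]-5-[(2E)-3,7-dimethylocta-2,6-dien-1-yl]-4-hydroxy-8,8-dimethyl-1,7-bis(3-methylbut-2-en-1-yl)bicyclo[3.3.1]non-3-ene-2,9-dione, via methyl oxocarbenium triflimide 16 (not isolated)
Conditions: Tf2NH (10 mol %), CH2Cl2, −40 → 0 °C
Reagents that add atoms: none
Why: Protonation ionizes the tertiary carbinol to the C8 cation, which is captured by C1, the β-carbon of the C1=C2 methyl enol ether; the resulting oxocarbenium ion 16 is hydrolysed by the water just released, giving the C2 ketone and methanol, so the acid turns over. The closest known reaction types are the biomimetic acid-mediated cyclization of dearomatized acylphloroglucinol methyl enol ethers to type B bicyclic cores and the acid-mediated SN1 tert-alkylation of enol ethers, both of which forge quaternary–quaternary bonds. Ring B closes in a 6-(enolexo)-exo-tet mode through a chair in which C7-prenyl is equatorial, which the (6R) epimer allows. C1 is the only new stereocenter, and its configuration is dictated by C5 because the three-atom tether can deliver C8 only to the face of ring A that carries the C5–C6 bond; C7 comes unchanged from (R)-lavandulol. The step needs C- over O-alkylation, C1 over C3, and ionization without alkene protonation: O2 is capped as the ether, trapping at O9 or O4 should be reversible under acid whereas C–C bond formation is not, C3 is deactivated by the aroyl group, and a tertiary carbinol should ionize at an acid strength and temperature at which the prenyl and geranyl alkenes are not protonated.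

Step 9
Reactants: 17 the bis-allyl ether
Product: 18 (1R,5R,7S)-3-(3,4-dihydroxybenzoyl)-5-[(2E)-3,7-dimethylocta-2,6-dien-1-yl]-4-hydroxy-8,8-dimethyl-1,7-bis(3-methylbut-2-en-1-yl)bicyclo[3.3.1]non-3-ene-2,9-dione
Conditions: Pd(PPh3)4 (5 mol %), morpholine, THF, rt, argon
Reagents that add atoms: none
Why: Tsuji–Trost deallylation, in which zerovalent palladium ionizes the two aryl allyl ethers and morpholine captures the allyl fragments; the C-prenyl and C-geranyl groups carry no leaving group, the fully substituted C3 cannot be C-allylated, and no stereocenter is affected.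

Compound list
1 | 3,4-dihydroxybenzonitrile | N#Cc1ccc(O)c(O)c1 | starting material
2 | allyl bromide | C=CCBr | starting material
3 | 3,4-bis(prop-2-en-1-yloxy)benzonitrile | N#Cc1ccc(OCC=C)c(OCC=C)c1 | intermediate
4 | 5-methoxyresorcinol | COc1cc(O)cc(O)c1 | starting material
5 | [3,4-bis(prop-2-en-1-yloxy)phenyl](2,4-dihydroxy-6-methoxyphenyl)methaniminium chloride | COc1cc(O)cc(O)c1C(=[NH2+])c1ccc(OCC=C)c(OCC=C)c1.[Cl-] | intermediate
6 | [3,4-bis(prop-2-en-1-yloxy)phenyl](2,4-dihydroxy-6-methoxyphenyl)methanone | COc1cc(O)cc(O)c1C(=O)c1ccc(OCC=C)c(OCC=C)c1 | intermediate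
7 | geranyl bromide, (2E)-1-bromo-3,7-dimethylocta-2,6-diene | CC(C)=CCC/C(C)=C/CBr | starting material
8 | [3,4-bis(prop-2-en-1-yloxy)phenyl]{3-[(2E)-3,7-dimethylocta-2,6-dien-1-yl]-2,4-dihydroxy-6-methoxyphenyl}methanone | COc1cc(O)c(C/C=C(\C)CCC=C(C)C)c(O)c1C(=O)c1ccc(OCC=C)c(OCC=C)c1 | intermediate
9 | prenyl bromide, 1-bromo-3-methylbut-2-ene | CC(C)=CCBr | starting material
10 | [3,4-bis(prop-2-en-1-yloxy)phenyl]{3-[(2E)-3,7-dimethylocta-2,6-dien-1-yl]-2,4-dihydroxy-6-methoxy-5-(3-methylbut-2-en-1-yl)phenyl}methanone | COc1c(CC=C(C)C)c(O)c(C/C=C(\C)CCC=C(C)C)c(O)c1C(=O)c1ccc(OCC=C)c(OCC=C)c1 | intermediate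
11 | (R)-lavandulol, (2R)-5-methyl-2-(prop-1-en-2-yl)hex-4-en-1-ol | OC[C@H](CC=C(C)C)C(C)=C | starting material
12 | (2S)-3-methyl-2-(3-methylbut-2-en-1-yl)butane-1,3-diol | OC[C@H](CC=C(C)C)C(C)(C)O | intermediate
13 | (2S)-3-hydroxy-3-methyl-2-(3-methylbut-2-en-1-yl)butyl trifluoromethanesulfonate | O=S(=O)(OC[C@H](CC=C(C)C)C(C)(C)O)C(F)(F)F | intermediate
14 | dilithium bis-phenoxide of 10 | [Li+].[Li+].COc1c(CC=C(C)C)c([O-])c(C/C=C(\C)CCC=C(C)C)c([O-])c1C(=O)c1ccc(OCC=C)c(OCC=C)c1 | intermediate
15 | (6R)-4-[3,4-bis(prop-2-en-1-yloxy)benzoyl]-6-[(2E)-3,7-dimethylocta-2,6-dien-1-yl]-5-hydroxy-6-[(2S)-3-hydroxy-3-methyl-2-(3-methylbut-2-en-1-yl)butyl]-3-methoxy-2-(3-methylbut-2-en-1-yl)cyclohexa-2,4-dien-1-one | O=C1C(CC=C(C)C)=C(OC)C(C(=O)c2ccc(OCC=C)c(OCC=C)c2)=C(O)[C@@]1(C/C=C(\C)CCC=C(C)C)C[C@H](CC=C(C)C)C(C)(C)O | intermediate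
16 | C2 O-methyl oxocarbenium ion of 17, triflimide salt | CC(C)=CCC/C(C)=C/C[C@@]12C[C@H](CC=C(C)C)C(C)(C)[C@@](CC=C(C)C)(C(=[O+]C)C(C(=O)c3ccc(OCC=C)c(OCC=C)c3)=C1O)C2=O.O=S(=O)([N-]S(=O)(=O)C(F)(F)F)C(F)(F)F | intermediate
17 | (1R,5R,7S)-3-[3,4-bis(prop-2-en-1-yloxy)benzoyl]-5-[(2E)-3,7-dimethylocta-2,6-dien-1-yl]-4-hydroxy-8,8-dimethyl-1,7-bis(3-methylbut-2-en-1-yl)bicyclo[3.3.1]non-3-ene-2,9-dione | CC(C)=CCC/C(C)=C/C[C@@]12C[C@H](CC=C(C)C)C(C)(C)[C@@](CC=C(C)C)(C(=O)C(C(=O)c3ccc(OCC=C)c(OCC=C)c3)=C1O)C2=O | intermediate
18 | (1R,5R,7S)-3-(3,4-dihydroxybenzoyl)-5-[(2E)-3,7-dimethylocta-2,6-dien-1-yl]-4-hydroxy-8,8-dimethyl-1,7-bis(3-methylbut-2-en-1-yl)bicyclo[3.3.1]non-3-ene-2,9-dione | CC(C)=CCC/C(C)=C/C[C@@]12C[C@H](CC=C(C)C)C(C)(C)[C@@](CC=C(C)C)(C(=O)C(C(=O)c3ccc(O)c(O)c3)=C1O)C2=O | target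

Total step count: 9. Longest linear sequence: 7 steps (steps 1, 2, 3, 4, 7, 8, 9); steps 5 and 6 form the convergent branch.

Steps most likely to fail

Step 8. The C8 cation may be captured kinetically by the flanking carbonyl or enol oxygens (O-cyclization), lose a proton to give alkenes, or suffer a 1,2-hydride shift from C7 that would scramble that stereocenter. The acid may also start a proton-initiated cyclization of the geranyl chain. The fallback gives up ionization of a carbinol and uses the established protic variant, in which the cation arises by protonation of an alkene in a solvent where formate and oxygen adducts revert. It sets out from 10 and 11: (R)-lavandulol 11 is converted with Tf2O and 2,6-lutidine at −78 °C into (2R)-5-methyl-2-(prop-1-en-2-yl)hex-4-en-1-yl trifluoromethanesulfonate F1, which alkylates the dilithium salt of 10 at C5 as in step 7 to give the lavandulyl dienone F2 (isolated from its C5 epimer as before). F2 is stirred in neat formic acid at room temperature, where protonation of the isopropenyl group should give the same C8 cation, C1 closes ring B and the methyl group is lost as methyl formate. The route is rejoined at 17. The price is competing protonation of the geranyl terminus, to be limited by stopping at partial conversion and recycling F2.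

Step 7. The triflate may alkylate oxygen or the prenyl-bearing carbon instead of C5, the hydroxy triflate may close to an oxetane before it is consumed, and the two faces of C5 are not differentiated, so that material is lost on separation. The fallback inverts the order of the two C5 substituents, so that the sluggish triflate meets an unsubstituted ring carbon and the quaternary centre is made with an allylic bromide under chiral ion-pair control. It sets out from 6 and 13: the dilithium salt of 6 (LiN(SiMe3)2, THF) is alkylated by 13 at the C–H between the two hydroxyls, with rearomatization, to give the side-chain ketone F3. C-prenylation of F3 with 9 and KOH at the remaining ring C–H gives the fully substituted ketone F4. Asymmetric phase-transfer alkylative dearomatization of F4 with geranyl bromide 7 (CsOH·H2O, N-(9-anthracenylmethyl)cinchonidinium bromide or its cinchonine-derived pseudo-enantiomer, toluene, −40 °C) then sets C5 under catalyst control and rejoins the route at 15.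

Step 3. O-alkylation, alkylation at the carbon next to the methoxy group and double alkylation may compete with mono-C-geranylation between the hydroxyls. The fallback fixes the position of the geranyl group by directed ortho-metalation before the ketone is made. It sets out from 4 and 3 (the Hoesch step is bypassed as well). 5-Methoxyresorcinol 4 is protected with MOMCl and iPr2NEt as 1-methoxy-3,5-bis(methoxymethoxy)benzene F5. Lithiation with n-BuLi between the two OMOM groups, transmetalation with CuBr·SMe2 and alkylation with 7 gives the 2-geranyl arene F6. A second lithiation (n-BuLi, TMEDA) at the position between OMOM and OMe, addition to nitrile 3 and mild acidic hydrolysis of the ketimine gives the protected ketone F7. Removal of both MOM groups with TMSOTf and 2,2'-bipyridyl, then water, rejoins the route at 8.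

Further compounds
F1 | step 8 | (2R)-5-methyl-2-(prop-1-en-2-yl)hex-4-en-1-yl trifluoromethanesulfonate | O=S(=O)(OC[C@H](CC=C(C)C)C(C)=C)C(F)(F)F
F2 | step 8 | (6R)-4-[3,4-bis(prop-2-en-1-yloxy)benzoyl]-6-[(2E)-3,7-dimethylocta-2,6-dien-1-yl]-5-hydroxy-3-methoxy-2-(3-methylbut-2-en-1-yl)-6-[(2S)-5-methyl-2-(prop-1-en-2-yl)hex-4-en-1-yl]cyclohexa-2,4-dien-1-one | O=C1C(CC=C(C)C)=C(OC)C(C(=O)c2ccc(OCC=C)c(OCC=C)c2)=C(O)[C@@]1(C/C=C(\C)CCC=C(C)C)C[C@H](CC=C(C)C)C(C)=C
F3 | step 7 | [3,4-bis(prop-2-en-1-yloxy)phenyl]{2,4-dihydroxy-3-[(2S)-3-hydroxy-3-methyl-2-(3-methylbut-2-en-1-yl)butyl]-6-methoxyphenyl}methanone | COc1cc(O)c(C[C@H](CC=C(C)C)C(C)(C)O)c(O)c1C(=O)c1ccc(OCC=C)c(OCC=C)c1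
F4 | step 7 | [3,4-bis(prop-2-en-1-yloxy)phenyl]{2,4-dihydroxy-3-[(2S)-3-hydroxy-3-methyl-2-(3-methylbut-2-en-1-yl)butyl]-6-methoxy-5-(3-methylbut-2-en-1-yl)phenyl}methanone | COc1c(CC=C(C)C)c(O)c(C[C@H](CC=C(C)C)C(C)(C)O)c(O)c1C(=O)c1ccc(OCC=C)c(OCC=C)c1
F5 | step 3 | 1-methoxy-3,5-bis(methoxymethoxy)benzene | COCOc1cc(OC)cc(OCOC)c1
F6 | step 3 | 2-[(2E)-3,7-dimethylocta-2,6-dien-1-yl]-5-methoxy-1,3-bis(methoxymethoxy)benzene | COCOc1cc(OC)cc(OCOC)c1C/C=C(\C)CCC=C(C)C
F7 | step 3 | [3,4-bis(prop-2-en-1-yloxy)phenyl]{3-[(2E)-3,7-dimethylocta-2,6-dien-1-yl]-6-methoxy-2,4-bis(methoxymethoxy)phenyl}methanone | COCOc1cc(OC)c(C(=O)c2ccc(OCC=C)c(OCC=C)c2)c(OCOC)c1C/C=C(\C)CCC=C(C)C
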